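**Retrosynthetic overview**
- Target ⇐ Δ11-olefin by α-face epoxidation and trans-diaxial hydrolysis (last operation).
- C16–C2 bond and C1–OMe ⇐ bromosphaerol-type tricycle with a Δ1 olefin and an axial C16 electrophile on C5: the biogenetic cyclohexenylmethyl → bicyclo[2.2.1] closure with methanol capture (last ring).
- Rings B and C ⇐ intramolecular Diels–Alder reaction (C5–C14 and C3–C4 bonds) of an (E)-butadienyl group and an (E)-2-alkyl-4-methylpent-2-enal carried on ring D. This is the one ring construction with no cationic biogenetic counterpart.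
- Ring D with the C9 bromide ⇐ enantioselective bromonium-induced cyclisation of an acyclic (2E,4E,8E)-trienal (first ring, sets absolute configuration).
- Trienal ⇐ geranyl acetate + C3 acetal Grignard + formyl ylide. Ring order: D → B/C together → bicyclo[2.2.1] bridge.

Locants used below: C1 CH–OMe; C2 bridgehead CH; C3 CH2; C4 CH–iPr; C5 quaternary bridgehead; C6, C7 CH2; C8 C–CH3; C9 CHBr; C10 CH2; C11 CHOH; C12 C(OH)CH3; C13 CH joining C8/C12/C14; C14 CH joining C13/C1/C5; C16 CH2 bridge C5–C2. With these locants the target is S at all ten stereocentres.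

Assumption: the catalyst antipode in step 6 is the one that gives (1R,5S,6S)-10; the sense of induction is taken from homogeranylarene cases and is not proven for this substrate.

Nothing here has been run; steps 6 and 11 go beyond known scope and are marked as such.

**Route**

Step 1
Reactants: 1 geranyl acetate [(2E)-3,7-dimethylocta-2,6-dien-1-yl acetate]
Product: 2 (2E,6E)-8-hydroxy-3,7-dimethylocta-2,6-dien-1-yl acetate
Conditions: SeO2 (10 mol %), t-BuOOH (3 equiv), salicylic acid (10 mol %), CH2Cl2, 25 °C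
Reagents that add atoms: tert-butyl hydroperoxide, CC(C)(C)OO
Why: SeO2-catalysed allylic oxidation (ene/[2,3] sequence) attacks the (E)-methyl of the distal trisubstituted olefin because the allylic acetate deactivates the C2 olefin; no stereocentre is formed.

Step 2
Reactants: 2 (2E,6E)-8-hydroxy-3,7-dimethylocta-2,6-dien-1-yl acetate
Product: 3 (2E,6E)-8-bromo-3,7-dimethylocta-2,6-dien-1-yl acetate
Conditions: CBr4, PPh3, CH2Cl2, −20 → 0 °C
Reagents that add atoms: carbon tetrabromide, BrC(Br)(Br)Br
Why: Appel bromination of the primary allylic alcohol proceeds by SN2 on the alkoxyphosphonium ion without allylic transposition at low temperature.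

Step 3
Reactants: 3 (2E,6E)-8-bromo-3,7-dimethylocta-2,6-dien-1-yl acetate; 4 2-(2-bromoethyl)-1,3-dioxolane
Product: 5 (2E,6E)-10-(1,3-dioxolan-2-yl)-3,7-dimethyldeca-2,6-dien-1-yl acetate
Conditions: 4, Mg, THF, 25 °C; then 3, Li2CuCl4 (3 mol %), THF, −78 → −20 °C
Reagents that add atoms: none
Why: Kochi copper-catalysed Grignard/allylic bromide coupling gives α-substitution with retention of the E olefin and is much faster at −78 °C than attack on the acetate.

Step 4
Reactants: 5 (2E,6E)-10-(1,3-dioxolan-2-yl)-3,7-dimethyldeca-2,6-dien-1-yl acetate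
Product: 6 (2E,6E)-10-(1,3-dioxolan-2-yl)-3,7-dimethyldeca-2,6-dien-1-ol
Conditions: K2CO3 (0.2 equiv), MeOH, 0 → 25 °C
Reagents that add atoms: none
Why: Base-catalysed transesterification (methanolysis) frees the allylic alcohol while the dioxolane is inert to base.

Step 5
Reactants: 6 (2E,6E)-10-(1,3-dioxolan-2-yl)-3,7-dimethyldeca-2,6-dien-1-ol; 7 (triphenylphosphoranylidene)acetaldehyde
Product: 9 (2E,4E,8E)-12-(1,3-dioxolan-2-yl)-5,9-dimethyldodeca-2,4,8-trienal, via dienal 8 (not isolated)
Conditions: activated MnO2 (15 equiv), 7 (1.2 equiv), toluene, 70 °C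
Reagents that add atoms: none
Why: Tandem MnO2 oxidation/Wittig olefination converts the allylic alcohol to the 2E-enal and then, with the stabilised formyl ylide, to the E,E-dienal, which is less electrophilic than the enal so double homologation is limited.

Step 6
Reactants: 9 (2E,4E,8E)-12-(1,3-dioxolan-2-yl)-5,9-dimethyldodeca-2,4,8-trienal
Product: 10 (2E)-3-[(1R,5S,6S)-5-bromo-6-[3-(1,3-dioxolan-2-yl)propyl]-2,6-dimethylcyclohex-2-en-1-yl]prop-2-enal
Conditions: 1,3-dibromo-5,5-dimethylhydantoin (0.55 equiv), (R)-BINOL-derived thiophosphoramide Lewis-base catalyst (10 mol %), CH2Cl2–toluene, −78 °C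
Reagents that add atoms: 1,3-dibromo-5,5-dimethylhydantoin, CC1(C)N(Br)C(=O)N(Br)C1=O
Why: Proposed new method: a Lewis-base-catalysed enantioselective bromonium-induced polyene cyclisation (closest known types: thiophosphoramide/DBDMH bromocyclisation of homogeranylarenes and the pseudoionone → α-ionone cyclisation) in which Br+ goes to the only electron-rich olefin (C8=C9), C4 of the deactivated dienal attacks C9 through a chair transition state (Br and the C10 chain equatorial, methyl axial, side chain equatorial) and the tertiary cation loses H-6 to give the endocyclic olefin, so the relative configuration of target C8, C9 and C13 comes from the two E olefins and the absolute configuration from the catalyst.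

Step 7
Reactants: 10 (2E)-3-[(1R,5S,6S)-5-bromo-6-[3-(1,3-dioxolan-2-yl)propyl]-2,6-dimethylcyclohex-2-en-1-yl]prop-2-enal; 11 methyltriphenylphosphonium bromide
Product: 12 2-{3-[(1S,2R,6S)-6-bromo-2-[(1E)-buta-1,3-dien-1-yl]-1,3-dimethylcyclohex-3-en-1-yl]propyl}-1,3-dioxolane
Conditions: 11, KHMDS, THF, 0 °C; then 10, −78 → 0 °C
Reagents that add atoms: none
Why: Wittig methylenation of the enal gives the (E)-1-substituted butadiene with the existing E olefin untouched; the equatorial bromide has no anti-periplanar hydrogen for E2 and no stereocentre changes.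

Step 8
Reactants: 12 2-{3-[(1S,2R,6S)-6-bromo-2-[(1E)-buta-1,3-dien-1-yl]-1,3-dimethylcyclohex-3-en-1-yl]propyl}-1,3-dioxolane; 13 isobutyraldehyde (2-methylpropanal)
Product: 15 (2E)-2-{2-[(1S,2R,6S)-6-bromo-2-[(1E)-buta-1,3-dien-1-yl]-1,3-dimethylcyclohex-3-en-1-yl]ethyl}-4-methylpent-2-enal, via butanal 14 (not isolated)
Conditions: 1 M aq HCl (0.3 equiv), THF–H2O, 25 °C; then pyrrolidine (0.6 equiv), 13 (5 equiv), 40 °C
Reagents that add atoms: water, O
Why: Acid hydrolysis of the dioxolane followed by amine-catalysed crossed aldol condensation (enamine addition/elimination) with excess isobutyraldehyde, whose own aldol cannot dehydrate so the cross-condensation wins, gives the thermodynamic E-enal with isopropyl trans to CHO.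

Step 9
Reactants: 15 (2E)-2-{2-[(1S,2R,6S)-6-bromo-2-[(1E)-buta-1,3-dien-1-yl]-1,3-dimethylcyclohex-3-en-1-yl]ethyl}-4-methylpent-2-enal
Product: 16 tricyclic aldehyde (4S,5S,8S,9S,13R,14S): rings B/C/D trans-anti-trans; C1=C2 and C11=C12 olefins; C16 formyl axial on C5; C4 isopropyl trans to C16; C8 methyl; C9 equatorial bromide
Conditions: Me2AlCl (1.1 equiv), CH2Cl2, −78 → −30 °C
Reagents that add atoms: none
Why: Lewis-acid-promoted intramolecular Diels–Alder reaction through the chair-like anti transition state with the formyl group endo gives the trans B/C fusion anti to ring D (H-14 trans to C16) and, by suprafacial addition to the E-enal, isopropyl trans to C16, so C5, C14 and C4 are set together under control of C8 and C13.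

Step 10
Reactants: 16 tricyclic aldehyde
Product: 17 tricyclic neopentyl alcohol (4S,5S,8S,9S,13R,14S): as 16 with C16 = CH2OH
Conditions: NaBH4, MeOH–THF, 0 °C
Reagents that add atoms: none
Why: Borohydride reduction of the hindered aldehyde leaves the bromide, both olefins and all stereocentres untouched.

Step 11
Reactants: 17 tricyclic neopentyl alcohol
Product: 19 tetracyclic methyl ether (1S,2S,4S,5S,8S,9S,13R,14S): C16 bridges C5 and C2; C1–OMe endo (anti to C16); C11=C12 olefin retained, via triflate 18 (not isolated)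
Conditions: Tf2O (1.05 equiv), 2,6-di-tert-butyl-4-methylpyridine, CH2Cl2, −78 °C; then MeOH–HFIP (1:3), 0 → 40 °C
Reagents that add atoms: trifluoromethanesulfonic anhydride, O=S(=O)(OS(=O)(=O)C(F)(F)F)C(F)(F)F (CF3SO2 group, present in 18 only); methanol, CO
Why: Proposed new method: π-assisted solvolysis of a neopentyl triflate (closest known types: the π-route to norbornyl cations and the terpinyl → bornyl cyclisation) in which the axial C16, held over ring B, is attacked by C2 of the Δ1 olefin and methanol captures the C16-bridged cation at C1 anti to C16 (bornyl-type endo capture), so C2 and C1 are set by this anti addition.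

Step 12
Reactants: 19 tetracyclic methyl ether
Product: 21 target CNP0130529.1 (1S,2S,4S,5S,8S,9S,11S,12S,13S,14S), via epoxide 20 (not isolated)
Conditions: dimethyldioxirane, acetone, 0 °C; then 5% aq HClO4, THF, 25 °C
Reagents that add atoms: dimethyldioxirane, CC1(C)OO1; water, O
Why: Epoxidation of the trisubstituted olefin occurs on the α-face anti to the axial C8 methyl, and acid-catalysed hydrolysis follows the Fürst–Plattner rule with water attacking tertiary C12 axially from the β-face to give the trans-diaxial 11,12-diol.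

**Compound list**

1 | geranyl acetate | CC(=O)OC/C=C(C)/CCC=C(C)C | starting material
2 | (2E,6E)-8-hydroxy-3,7-dimethylocta-2,6-dien-1-yl acetate | CC(=O)OC/C=C(C)/CC/C=C(C)/CO | intermediate
3 | (2E,6E)-8-bromo-3,7-dimethylocta-2,6-dien-1-yl acetate | CC(=O)OC/C=C(C)/CC/C=C(C)/CBr | intermediate
4 | 2-(2-bromoethyl)-1,3-dioxolane | BrCCC1OCCO1 | starting material
5 | (2E,6E)-10-(1,3-dioxolan-2-yl)-3,7-dimethyldeca-2,6-dien-1-yl acetate | CC(=O)OC/C=C(C)/CC/C=C(C)/CCCC1OCCO1 | intermediate
6 | (2E,6E)-10-(1,3-dioxolan-2-yl)-3,7-dimethyldeca-2,6-dien-1-ol | OC/C=C(C)/CC/C=C(C)/CCCC1OCCO1 | intermediate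
7 | (triphenylphosphoranylidene)acetaldehyde | O=CC=P(c1ccccc1)(c1ccccc1)c1ccccc1 | starting material
8 | (2E,6E)-10-(1,3-dioxolan-2-yl)-3,7-dimethyldeca-2,6-dienal | O=C/C=C(C)/CC/C=C(C)/CCCC1OCCO1 | intermediate (not isolated)
9 | (2E,4E,8E)-12-(1,3-dioxolan-2-yl)-5,9-dimethyldodeca-2,4,8-trienal | O=C/C=C/C=C(C)/CC/C=C(C)/CCCC1OCCO1 | intermediate
10 | (2E)-3-[(1R,5S,6S)-5-bromo-6-[3-(1,3-dioxolan-2-yl)propyl]-2,6-dimethylcyclohex-2-en-1-yl]prop-2-enal | O=C/C=C/[C@@H]1C(C)=CC[C@H](Br)[C@@]1(C)CCCC2OCCO2 | intermediate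
11 | methyltriphenylphosphonium bromide | C[P+](c1ccccc1)(c1ccccc1)c1ccccc1.[Br-] | starting material
12 | 2-{3-[(1S,2R,6S)-6-bromo-2-[(1E)-buta-1,3-dien-1-yl]-1,3-dimethylcyclohex-3-en-1-yl]propyl}-1,3-dioxolane | C=C/C=C/[C@@H]1C(C)=CC[C@H](Br)[C@@]1(C)CCCC2OCCO2 | intermediate
13 | isobutyraldehyde | CC(C)C=O | starting material
14 | 4-[(1S,2R,6S)-6-bromo-2-[(1E)-buta-1,3-dien-1-yl]-1,3-dimethylcyclohex-3-en-1-yl]butanal | C=C/C=C/[C@@H]1C(C)=CC[C@H](Br)[C@@]1(C)CCCC=O | intermediate (not isolated)
15 | (2E)-2-{2-[(1S,2R,6S)-6-bromo-2-[(1E)-buta-1,3-dien-1-yl]-1,3-dimethylcyclohex-3-en-1-yl]ethyl}-4-methylpent-2-enal | C=C/C=C/[C@@H]1C(C)=CC[C@H](Br)[C@@]1(C)CC/C(C=O)=C\C(C)C | intermediate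
16 | tricyclic aldehyde (4S,5S,8S,9S,13R,14S), C16 = CHO, Δ1 and Δ11 olefins | C1=CC[C@@H](C(C)C)[C@@]2(C=O)CC[C@@]3(C)[C@H]([C@H]12)C(C)=CC[C@@H]3Br | intermediate
17 | tricyclic alcohol (4S,5S,8S,9S,13R,14S), C16 = CH2OH | C1=CC[C@@H](C(C)C)[C@@]2(CO)CC[C@@]3(C)[C@H]([C@H]12)C(C)=CC[C@@H]3Br | intermediate
18 | tricyclic C16 triflate (4S,5S,8S,9S,13R,14S) | C1=CC[C@@H](C(C)C)[C@@]2(COS(=O)(=O)C(F)(F)F)CC[C@@]3(C)[C@H]([C@H]12)C(C)=CC[C@@H]3Br | intermediate (not isolated)
19 | tetracyclic methyl ether (1S,2S,4S,5S,8S,9S,13R,14S), Δ11 olefin | CO[C@H]1[C@H]2C[C@@H](C(C)C)[C@]3(CC[C@@]4(C)[C@H]([C@H]13)C(C)=CC[C@@H]4Br)C2 | intermediate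
20 | 11α,12α-epoxide of 19 (11S,12R) | CO[C@H]1[C@H]2C[C@@H](C(C)C)[C@]3(CC[C@@]4(C)[C@H]([C@H]13)[C@@]5(C)O[C@H]5C[C@@H]4Br)C2 | intermediate (not isolated)
21 | CNP0130529.1 | CO[C@H]1[C@H]2C[C@@H](C(C)C)[C@]3(CC[C@@]4(C)[C@H]([C@H]13)[C@](C)(O)[C@@H](O)C[C@@H]4Br)C2 | target

**Step count and risks**

Total step count: 12. Longest linear sequence: 12 steps from geranyl acetate (4, 7, 11 and 13 are purchased).

Steps most likely to fail:

Step 6 (enantioselective bromocyclisation onto a deactivated dienal, with regioselective proton loss). The risks are low ee, halide capture of the bromonium ion, and exocyclic or conjugated olefin isomers. The fallback sets out from 9 and returns at 10. Shi epoxidation with the D-fructose-derived ketone and Oxone at 0 °C oxidises the only electron-rich olefin to (2E,4E)-7-{(2R,3R)-3-[3-(1,3-dioxolan-2-yl)propyl]-3-methyloxiran-2-yl}-5-methylhepta-2,4-dienal F1. Bromide opening at the secondary carbon with inversion (Li2NiBr4, THF) gives (2E,4E,8S,9R)-8-bromo-12-(1,3-dioxolan-2-yl)-9-hydroxy-5,9-dimethyldodeca-2,4-dienal F2. Ionisation of the tertiary hydroxyl in HFIP with catalytic HNTf2 at −20 °C, assisted by the neighbouring bromine, generates an enantiopure bromiranium ion. This cyclises stereospecifically (net retention at C9 of the chain) to 10, so the absolute configuration comes from the epoxidation instead of the bromine-transfer catalyst.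

Step 9 (intramolecular Diels–Alder reaction of a hindered trisubstituted enal). The risks are no reaction, cis fusion, or Lewis-acid-induced Prins reaction of the product aldehyde with the Δ1 olefin. The fallback sets out from 15 and returns at 16. Trimethyl orthoformate and PPTS in MeOH give the dimethyl acetal of 15 F3. Catalytic TMSOTf in CH2Cl2 at −78 °C ionises it to a vinyl oxocarbenium ion, a far stronger dienophile (ionic Diels–Alder reaction), and the cycloadduct is collected as the dimethyl acetal of 16 F4. Aqueous oxalic acid hydrolyses it to 16 without a stoichiometric aluminium Lewis acid ever meeting the free aldehyde.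

Step 11 (bicyclo[2.2.1] closure with methanol capture). The risks are 1,2-alkyl shift (ring expansion) of the neopentyl system and capture from the exo face after relaxation to the classical norbornyl cation. The fallback sets out from 17 and returns at 19; it fixes the C1 configuration by reduction instead of by kinetic capture, but does not help if ring expansion dominates. Triflate 18 is solvolysed in HFIP–H2O (2,6-lutidine) to the C1 alcohol, expected as the (1R) exo alcohol F5. Dess–Martin oxidation gives the C1 ketone F6. NaBH4 attacks from the exo face (syn to C16) and gives the (1S) endo alcohol F7. NaH/MeI then gives 19.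

Further compounds
F1 | step 6 | (2E,4E)-7-{(2R,3R)-3-[3-(1,3-dioxolan-2-yl)propyl]-3-methyloxiran-2-yl}-5-methylhepta-2,4-dienal | O=C/C=C/C=C(C)/CC[C@H]1O[C@]1(C)CCCC2OCCO2
F2 | step 6 | (2E,4E,8S,9R)-8-bromo-12-(1,3-dioxolan-2-yl)-9-hydroxy-5,9-dimethyldodeca-2,4-dienal | O=C/C=C/C=C(C)/CC[C@H](Br)[C@@](O)(C)CCCC1OCCO1
F3 | step 9 | dimethyl acetal of 15 | C=C/C=C/[C@@H]1C(C)=CC[C@H](Br)[C@@]1(C)CC/C(C(OC)OC)=C\C(C)C
F4 | step 9 | dimethyl acetal of 16 | C1=CC[C@@H](C(C)C)[C@@]2(C(OC)OC)CC[C@@]3(C)[C@H]([C@H]12)C(C)=CC[C@@H]3Br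
F5 | step 11 | (1R) exo alcohol, C1 epimer of the O-demethyl analogue of 19 | O[C@@H]1[C@H]2C[C@@H](C(C)C)[C@]3(CC[C@@]4(C)[C@H]([C@H]13)C(C)=CC[C@@H]4Br)C2
F6 | step 11 | C1 ketone of the tetracycle | O=C1[C@H]2C[C@@H](C(C)C)[C@]3(CC[C@@]4(C)[C@H]([C@H]13)C(C)=CC[C@@H]4Br)C2
F7 | step 11 | (1S) endo alcohol, O-demethyl analogue of 19 | O[C@H]1[C@H]2C[C@@H](C(C)C)[C@]3(CC[C@@]4(C)[C@H]([C@H]13)C(C)=CC[C@@H]4Br)C2
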